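**Plan**

1. Retrosynthetic cuts, last bond first: the lactone C19–O bond; the peroxide O–C14 bond, then O–C17 back to an (E)-C16=C17 alkene; the C13–C14 bond; and, in one operation, C4–C5 and C9–C10 of the decalin.
2. Enabling feature: rings A and B are a trans-decalin with quaternary C4 and C10, a C9 side chain and a methyl-bearing oxygenated C8. This is the pattern left by chair–chair folding of an (E,E)-epoxy-triene whose C8 radical ends as an exocyclic methylene.
3. Forward, part 1: farnesylacetone ketal, then the C3/C4 epoxide, then rings A and B together (step 6). C3 is deoxygenated, the C4 arm is oxidised to the acid, and the C8 methylene is moved into ring B and turned into the 6α,8α-diol through the 7-en-6-one.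
4. Forward, part 2: the C14–C19 aldehyde is joined at C13 (step 22), the 1,2-dioxane is closed (steps 25–26) and the lactone is formed last (step 28).
5. Stereochemistry of the decalin: C3 (Sharpless epoxidation) relays to C4, C5, C9 and C10 through the (E)-alkenes; C8 comes from α-face epoxidation of the enone, C6 from a thermodynamic dissolving-metal reduction.
6. Stereochemistry of the side chain: C14 from an asymmetric Nozaki–Hiyama–Kishi coupling followed by one SN2 inversion; C16 and C17 from a Shi epoxidation and inversion at C17 by H2O2.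

Key step: step 6

Numbering: decalin C1–C10 (ring A = C1–C5, C10; ring B = C5–C10); side chain C11–C19 counted outward from C9; substituent carbons are named by the carbon that carries them.

Assumption: the SMILES is read literally, so the γ-lactone is trans-fused to the 1,2-dioxane (14R,16S,17R; H on C16 and the C17 methyl on opposite faces), and the route is built for that isomer.

**Route**

Step 1
Reactants: 1 (2E,6E)-farnesyl bromide; 2 ethyl acetoacetate
Product: 5 (5E,9E)-farnesylacetone, via β-keto ester 3 (not isolated), via β-keto acid 4 (not isolated)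
Conditions: NaOEt, EtOH, 0 °C to rt; then aq. NaOH, 60 °C; then aq. HCl, 60 °C
Reagents that add atoms: none
Why: Acetoacetic ester synthesis, in which SN2 C-alkylation of the sodium enolate at the primary allylic bromide leaves both (E)-alkenes untouched and saponification with decarboxylation should give the methyl ketone that supplies C13 and its future methylene carbon.

Step 2
Reactants: 5 (5E,9E)-farnesylacetone
Product: 6 ethylene ketal of 5 (2-methyl-2-[(3E,7E)-4,8,12-trimethyltrideca-3,7,11-trienyl]-1,3-dioxolane)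
Conditions: ethylene glycol, PPTS (cat.), benzene, reflux, Dean–Stark
Reagents that add atoms: ethylene glycol, OCCO
Why: Acid-catalysed ketalisation with azeotropic removal of water, which masks the ketone so that it can neither capture the C8 radical in step 6 nor be reduced in step 14.

Step 3
Reactants: 6 ketal
Product: 7 (2E,6E,10E)-allylic alcohol (terminal (E)-CH2OH, dioxolane at the other end)
Conditions: SeO2 (cat.), t-BuOOH, CH2Cl2, 0 °C to rt
Reagents that add atoms: tert-butyl hydroperoxide, CC(C)(C)OO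
Why: Selenium dioxide allylic hydroxylation (ene reaction then [2,3]-sigmatropic shift) prefers the terminal, most electron-rich trisubstituted alkene and its (E)-methyl group, so the (E)-2-methyl-2-en-1-ol should form.

Step 4
Reactants: 7 allylic alcohol
Product: 8 (2S,3S)-2,3-epoxy alcohol ((E,E)-diene and dioxolane unchanged)
Conditions: Ti(OiPr)4 (cat.), L-(+)-diethyl tartrate, t-BuOOH, 4 Å MS, CH2Cl2, −20 °C
Reagents that add atoms: tert-butyl hydroperoxide, CC(C)(C)OO
Why: Sharpless asymmetric epoxidation, in which only the allylic-alcohol alkene binds to the titanium tartrate and L-(+)-tartrate delivers oxygen to the face that gives the (2S,3S)-epoxide, i.e. the (S)-configured future C3 with the CH2O arm trans to the chain on the future C4.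

Step 5
Reactants: 8 epoxy alcohol
Product: 9 TBDPS ether of 8 (cyclisation precursor)
Conditions: TBDPSCl, imidazole, DMF, 0 °C to rt
Reagents that add atoms: tert-butyl(chloro)diphenylsilane, CC(C)(C)[Si](Cl)(c1ccccc1)c1ccccc1
Why: Imidazole-mediated silylation of the primary alcohol under non-basic conditions that do not open or rearrange the epoxide; the bulky silyl group is wanted for the C4 selectivity of step 6.

Step 6
Reactants: 9 (E,E)-epoxy-diene TBDPS ether
Product: 11 bicyclic alcohol (3β-OH, 4α-CH2OTBDPS, 4β-CH3, 5α-H, C8 exocyclic methylene, 9β-[2-(2-methyl-1,3-dioxolan-2-yl)ethyl], 10β-CH3), via titanium alkoxide 10 (not isolated)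
Conditions: Cp2TiCl2 (2.5 equiv), Mn dust, degassed THF, rt, slow addition of 9; then aq. NaH2PO4
Reagents that add atoms: none
Why: Cp2TiCl (trivalent titanium), made in the flask from Cp2TiCl2 and Mn, gives one electron to the epoxide, which opens homolytically at the tertiary C4–O bond while C3 keeps its oxygen as the titanium alkoxide 10; this is the titanocene-mediated radical cyclisation of epoxypolyprenes (Nugent–RajanBabu epoxide opening followed by a polyene radical cascade). Ring A closes 6-endo-trig when the C4 radical adds to C5 of the C5=C10 alkene, and ring B closes 6-endo-trig when the resulting C10 radical adds to C9 of the C8=C9 alkene, both in a chair–chair fold; a second Cp2TiCl then removes a hydrogen from the methyl group next to the C8 radical and leaves the exocyclic methylene. C5, C10 and C9 are set by the (E)-geometry of the two alkenes in that fold (trans ring fusion, axial C10 methyl, equatorial C9 chain), and their absolute sense by the (S)-C3 centre, whose bulky O–Ti group lies equatorial. C4 is set at the planar radical stage, where the CH2OTBDPS arm should take the equatorial (α) site and the methyl the axial (β) site, which avoids a 1,3-diaxial contact of the large arm with the C10 methyl. The step needs 6-endo instead of 5-exo closure, which the trisubstituted alkenes secure by placing each new radical on a tertiary carbon, and it needs the chain ketone to stay out of the cascade, which the dioxolane secures.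

Step 7
Reactants: 11 bicyclic alcohol
Product: 12 O-(C3) imidazole-1-carbothioate of 11
Conditions: 1,1′-thiocarbonyldiimidazole, DMAP (cat.), toluene, 90 °C
Reagents that add atoms: 1,1′-thiocarbonyldiimidazole, S=C(n1ccnc1)n1ccnc1
Why: Neutral thioacylation of the hindered secondary alcohol (first half of a Barton–McCombie deoxygenation), chosen over a xanthate made with NaH so that no alkoxide can trigger O-to-O migration of the neighbouring silyl group.

Step 8
Reactants: 12 thiocarbamate
Product: 13 3-deoxy decalin (4α-CH2OTBDPS, 4β-CH3, 5α-H, C8 exocyclic methylene, 9β-chain, 10β-CH3)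
Conditions: Bu3SnH, AIBN (cat.), toluene, 110 °C
Reagents that add atoms: none
Why: Barton–McCombie radical chain deoxygenation, in which the stannyl radical adds to C=S, β-scission gives the secondary C3 radical and this takes hydrogen from Bu3SnH, so the C3 stereocentre is removed and nothing else is touched.

Step 9
Reactants: 13 exocyclic alkene
Product: 14 C7=C8 alkene (C8 now carries a methyl; other centres as in 13)
Conditions: [N,N′-bis(3,5-di-tert-butylsalicylidene)-1,2-cyclohexanediaminato]CoCl (cat.), PhSiH3 (cat.), benzene, rt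
Reagents that add atoms: none
Why: Hydrogen-atom-transfer alkene isomerisation, in which a cobalt hydride formed from the silane gives hydrogen to the methylene carbon and the tertiary C8 radical returns a hydrogen from C7 (more accessible than the C9–H beside quaternary C10), so the alkene should move into ring B as the trisubstituted C7=C8 alkene without change at any stereocentre.

Step 10
Reactants: 14 C7=C8 alkene
Product: 15 7-en-6-one
Conditions: Rh2(caprolactamate)4 (cat.), t-BuOOH (70% aq.), K2CO3, CH2Cl2, rt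
Reagents that add atoms: tert-butyl hydroperoxide, CC(C)(C)OO
Why: Dirhodium-catalysed allylic oxidation with t-BuOOH, in which the tert-butylperoxyl radical abstracts hydrogen from C6 (the only secondary allylic position) and the mixed peroxide collapses to the conjugated ketone, while C5 stays trans-fused because that is the more stable arrangement.

Step 11
Reactants: 15 enone
Product: 16 7α,8α-epoxy-6-ketone (8β-CH3)
Conditions: H2O2 (30% aq.), NaOH, MeOH/THF, 0 °C to rt
Reagents that add atoms: hydrogen peroxide, OO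
Why: Weitz–Scheffer nucleophilic epoxidation, in which hydroperoxide adds to C8 from the α face, anti to the axial C10 methyl, and the enolate closes the epoxide on the same face, which sets C8 with oxygen α and methyl β.

Step 12
Reactants: 16 epoxy ketone silyl ether
Product: 17 epoxy ketone with free C4 hydroxymethyl
Conditions: Bu4NF, AcOH, THF, 50 °C
Reagents that add atoms: none
Why: Fluoride-mediated Si–O cleavage driven by the Si–F bond, buffered with acetic acid so that the epoxy ketone is not exposed to free alkoxide.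

Step 13
Reactants: 17 primary alcohol
Product: 18 C4 carboxylic acid (4α-CO2H, epoxy ketone and ketal unchanged)
Conditions: TEMPO (cat.), NaOCl (cat.), NaClO2, MeCN/NaH2PO4–Na2HPO4 buffer (pH 6.7), 35 °C
Reagents that add atoms: sodium chlorite, [Na+].[O-]Cl=O
Why: Nitroxyl-catalysed oxidation to the aldehyde with in-situ chlorite (Pinnick-type) oxidation to the acid at near-neutral pH, which the ketal and the epoxy ketone tolerate and which cannot epimerise the quaternary C4.

Step 14
Reactants: 18 epoxy keto acid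
Product: 20 6α,8α-dihydroxy acid (8β-CH3, ketal intact), via hydroxy ketone 19 (not isolated)
Conditions: Li, NH3(l)/THF, t-BuOH, −78 to −33 °C; then NH4Cl
Reagents that add atoms: none
Why: Dissolving-metal reduction, in which the ketyl radical anion opens the α,β-epoxy ketone at C7–O (C8–O and its configuration retained) and, after protonation by t-BuOH, the ketone is reduced under thermodynamic control to the equatorial 6α-alcohol (hydride reagents would attack from the α face and give the axial 6β-alcohol), while the carboxylate and the ketal are inert.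

Step 15
Reactants: 20 dihydroxy acid
Product: 21 methyl ester (6α-OH, 8α-OH)
Conditions: Me3SiCHN2, MeOH/toluene, 0 °C to rt
Reagents that add atoms: (trimethylsilyl)diazomethane, C[Si](C)(C)C=[N+]=[N-]
Why: O-Methylation of the carboxylic acid by the diazoalkane needs no activation of the hindered neopentyl carboxyl and leaves both alcohols untouched.

Step 16
Reactants: 21 diol ester
Product: 22 6α,8α-bis(TBS) ether
Conditions: t-BuMe2SiOTf (excess), 2,6-lutidine, CH2Cl2, 0 °C to rt
Reagents that add atoms: tert-butyldimethylsilyl trifluoromethanesulfonate, CC(C)(C)[Si](C)(C)OS(=O)(=O)C(F)(F)F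
Why: Silyl triflate/2,6-lutidine silylation is strong enough for the hindered secondary C6 and the tertiary C8 hydroxyl, and both must be capped so that the C8 oxygen cannot add to the C13 ketone in steps 17–18 and only the C14 hydroxyl is free at the mesylation.

Step 17
Reactants: 22 ketal
Product: 23 methyl ketone (C13=O)
Conditions: PPTS, acetone/H2O, 50 °C
Reagents that add atoms: water, O
Why: Acid-catalysed hydrolysis of the dioxolane under conditions mild enough for the hindered TBS ethers and the ester.

Step 18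
Reactants: 23 methyl ketone
Product: 25 1-alken-2-yl triflate (CH2=C(OTf)– at C13), via potassium enolate 24 (not isolated)
Conditions: KN(SiMe3)2, THF, −78 °C; then PhNTf2, −78 to 0 °C
Reagents that add atoms: N-phenylbis(trifluoromethanesulfonimide), O=S(=O)(N(c1ccccc1)S(=O)(=O)C(F)(F)F)C(F)(F)F
Why: Kinetic deprotonation of the methyl ketone at the methyl group by the hindered amide base and O-sulfonylation of the enolate should give the terminal enol triflate, the ester having no α-hydrogen and both hydroxyls being silylated.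

Step 19
Reactants: 26 but-3-yn-1-ol
Product: 27 TBDPS ether of 26
Conditions: TBDPSCl, imidazole, CH2Cl2, 0 °C to rt
Reagents that add atoms: tert-butyl(chloro)diphenylsilane, CC(C)(C)[Si](Cl)(c1ccccc1)c1ccccc1
Why: Standard imidazole-mediated silylation of a primary alcohol, giving a silyl ether that survives the acid of step 25.

Step 20
Reactants: 27 silyl ether of butynol; 28 oxirane
Product: 30 (E)-6-(tert-butyldiphenylsilyloxy)-4-methylhex-3-en-1-ol, via alkenylalane 29 (not isolated)
Conditions: Me3Al, Cp2ZrCl2 (cat.), CH2Cl2, 0 °C to rt; then n-BuLi, hexane/THF, −78 °C; then oxirane, −78 °C to rt; aq. HCl work-up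
Reagents that add atoms: trimethylaluminium, C[Al](C)C
Why: Negishi zirconium-catalysed carboalumination adds methyl and aluminium syn across the alkyne (methyl to the internal carbon), and the lithium alkenylalanate opens oxirane with retention at the alkenyl carbon, which fixes the (E)-trisubstituted C16=C17 alkene.

Step 21
Reactants: 30 homoallylic alcohol
Product: 31 (E)-6-(tert-butyldiphenylsilyloxy)-4-methylhex-3-enal
Conditions: Dess–Martin periodinane, NaHCO3, CH2Cl2, 0 °C; used at once
Reagents that add atoms: none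
Why: Dess–Martin oxidation under buffered, non-basic conditions gives the β,γ-unsaturated aldehyde without moving the alkene into conjugation, provided it is used without storage.

Step 22
Reactants: 25 alkenyl triflate; 31 aldehyde
Product: 32 (14S)-allylic alcohol (C13 exocyclic methylene, (E)-C16=C17, C19–OTBDPS)
Conditions: CrCl2 (cat.), chiral N-sulfonyl aminooxazoline ligand (cat.), NiCl2(2,9-dimethyl-1,10-phenanthroline) (cat.), Mn, Cp2ZrCl2, LiCl, MeCN, rt
Reagents that add atoms: none
Why: Catalytic asymmetric Nozaki–Hiyama–Kishi coupling, in which nickel inserts into the C–OTf bond, the alkenyl group passes to chromium and adds to the aldehyde inside the chiral chromium complex, whose ligand antipode is chosen to favour the 14S alcohol; ester, silyl ethers and the trisubstituted alkene are inert.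

Step 23
Reactants: 32 allylic alcohol
Product: 33 (14S,16S,17S)-epoxy alcohol
Conditions: L-fructose-derived Shi ketone (cat.), KHSO5 (as 2KHSO5·KHSO4·K2SO4), K2CO3, Bu4NHSO4 (cat.), MeCN/dimethoxymethane/aq. Na2B4O7 buffer, 0 °C
Reagents that add atoms: potassium peroxymonosulfate, [K+].[O-]S(=O)(=O)OO
Why: Shi epoxidation, in which the chiral dioxirane attacks the electron-rich (E)-trisubstituted alkene through a spiro transition state much faster than the 1,1-disubstituted alkene, and the enantiomer of the usual D-fructose catalyst should give the (16S,17S)-epoxide.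

Step 24
Reactants: 33 epoxy alcohol
Product: 34 (14S)-mesylate
Conditions: MsCl, Et3N, CH2Cl2, −20 °C; used without chromatography
Reagents that add atoms: methanesulfonyl chloride, CS(=O)(=O)Cl
Why: Sulfonylation (via sulfene) of the only free hydroxyl with retention at C14, which installs the leaving group and also stops this hydroxyl from opening the nearby epoxide under the acid of step 25.

Step 25
Reactants: 34 epoxy mesylate
Product: 35 (16S)-hydroxy (17R)-hydroperoxide
Conditions: H2O2 (anhydrous, in Et2O), H3PMo12O40 (cat.), Et2O, 0 °C to rt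
Reagents that add atoms: hydrogen peroxide, OO
Why: Acid-catalysed perhydrolysis of a trisubstituted epoxide, in which H2O2 opens the activated epoxide at the tertiary C17 with inversion (17R) while C16 keeps its oxygen and configuration.

Step 26
Reactants: 35 hydroperoxy mesylate
Product: 36 1,2-dioxane (14R,16S,17R; 16-OH, C17 carries CH3 and CH2CH2OTBDPS)
Conditions: Cs2CO3, DMF, 0 °C
Reagents that add atoms: none
Why: Intramolecular alkylation of a hydroperoxide (6-exo-tet SN2), in which the peroxide anion displaces the allylic mesylate with inversion (14S to 14R), SN2′ attack at the methylene carbon being disfavoured because it would need an eight-membered ring.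

Step 27
Reactants: 36 tris-silyl ether
Product: 37 tetraol (6α-OH, 8α-OH, 16-OH, 19-OH)
Conditions: Bu4NF, AcOH, THF, rt to 40 °C
Reagents that add atoms: none
Why: Fluoride-mediated cleavage of all three silyl ethers under buffered conditions that avoid base-induced (Kornblum–DeLaMare) cleavage of the secondary allylic peroxide.

Step 28
Reactants: 37 tetraol
Product: 40 CNP0162504.1 (target), via hydroxy aldehyde 38 (not isolated), via lactol 39 (not isolated)
Conditions: PhI(OAc)2, TEMPO (cat.), CH2Cl2, rt
Reagents that add atoms: none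
Why: Nitroxyl-catalysed oxidative lactonisation, in which the primary C19 alcohol is oxidised selectively, the aldehyde is trapped by the C16 hydroxyl as the lactol (both groups equatorial and trans on the dioxane chair) and this is oxidised on to the trans-fused γ-lactone without change at any stereocentre, the hindered secondary and tertiary alcohols and the peroxide being left alone.

**Compound list**

1 | (2E,6E)-farnesyl bromide | CC(C)=CCC/C(C)=C/CC/C(C)=C/CBr | starting material
2 | ethyl acetoacetate | CCOC(=O)CC(C)=O | starting material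
3 | ethyl (4E,8E)-2-acetyl-5,9,13-trimethyltetradeca-4,8,12-trienoate (β-keto ester, racemic at C2, not isolated) | CC(C)=CCC/C(C)=C/CC/C(C)=C/CC(C(C)=O)C(=O)OCC | intermediate
4 | (4E,8E)-2-acetyl-5,9,13-trimethyltetradeca-4,8,12-trienoic acid (β-keto acid, not isolated) | CC(C)=CCC/C(C)=C/CC/C(C)=C/CC(C(C)=O)C(=O)O | intermediate
5 | (5E,9E)-6,10,14-trimethylpentadeca-5,9,13-trien-2-one (farnesylacetone) | CC(C)=CCC/C(C)=C/CC/C(C)=C/CCC(C)=O | intermediate
6 | 2-methyl-2-[(3E,7E)-4,8,12-trimethyltrideca-3,7,11-trienyl]-1,3-dioxolane | CC(C)=CCC/C(C)=C/CC/C(C)=C/CCC1(C)OCCO1 | intermediate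
7 | (2E,6E,10E)-2,6,10-trimethyl-12-(2-methyl-1,3-dioxolan-2-yl)dodeca-2,6,10-trien-1-ol | OC/C(C)=C/CC/C(C)=C/CC/C(C)=C/CCC1(C)OCCO1 | intermediate
8 | [(2S,3S)-2-methyl-3-[(3E,7E)-3,7-dimethyl-9-(2-methyl-1,3-dioxolan-2-yl)nona-3,7-dienyl]oxiran-2-yl]methanol | CC1(OCCO1)CC/C=C(\C)CC/C=C(\C)CC[C@@H]1O[C@@]1(C)CO | intermediate
9 | TBDPS ether of 8 (cyclisation precursor) | CC1(OCCO1)CC/C=C(\C)CC/C=C(\C)CC[C@@H]1O[C@@]1(C)CO[Si](c1ccccc1)(c1ccccc1)C(C)(C)C | intermediate
10 | chlorobis(cyclopentadienyl)titanium 3β-alkoxide of 11 (not isolated) | CC1(OCCO1)CC[C@@H]1[C@@]2(C)CC[C@H](O[Ti](Cl)(C3C=CC=C3)C3C=CC=C3)[C@@](C)(CO[Si](c3ccccc3)(c3ccccc3)C(C)(C)C)[C@@H]2CCC1=C | intermediate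
11 | bicyclic alcohol: 3β-OH, 4α-CH2OTBDPS, 4β-CH3, 5α-H, C8 exocyclic methylene, 9β-[2-(2-methyl-1,3-dioxolan-2-yl)ethyl], 10β-CH3 | CC1(OCCO1)CC[C@@H]1[C@@]2(C)CC[C@H](O)[C@@](C)(CO[Si](c3ccccc3)(c3ccccc3)C(C)(C)C)[C@@H]2CCC1=C | intermediate
12 | O-(C3) imidazole-1-carbothioate of 11 | CC1(OCCO1)CC[C@@H]1[C@@]2(C)CC[C@H](OC(=S)n3ccnc3)[C@@](C)(CO[Si](c3ccccc3)(c3ccccc3)C(C)(C)C)[C@@H]2CCC1=C | intermediate
13 | 3-deoxy decalin with C8 exocyclic methylene (4α-CH2OTBDPS, 4β-CH3, 5α-H, 9β-chain, 10β-CH3) | CC1(OCCO1)CC[C@@H]1[C@@]2(C)CCC[C@@](C)(CO[Si](c3ccccc3)(c3ccccc3)C(C)(C)C)[C@@H]2CCC1=C | intermediate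
14 | C7=C8 alkene isomer of 13 (8-CH3) | CC1(OCCO1)CC[C@@H]1[C@@]2(C)CCC[C@@](C)(CO[Si](c3ccccc3)(c3ccccc3)C(C)(C)C)[C@@H]2CC=C1C | intermediate
15 | 7-en-6-one | CC1(OCCO1)CC[C@@H]1[C@@]2(C)CCC[C@@](C)(CO[Si](c3ccccc3)(c3ccccc3)C(C)(C)C)[C@@H]2C(=O)C=C1C | intermediate
16 | 7α,8α-epoxy-6-ketone (8β-CH3) | CC1(OCCO1)CC[C@@H]1[C@@]2(C)CCC[C@@](C)(CO[Si](c3ccccc3)(c3ccccc3)C(C)(C)C)[C@@H]2C(=O)[C@H]3O[C@@]13C | intermediate
17 | epoxy ketone with free 4α-CH2OH | CC1(OCCO1)CC[C@@H]1[C@@]2(C)CCC[C@@](C)(CO)[C@@H]2C(=O)[C@H]3O[C@@]13C | intermediate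
18 | epoxy keto acid (4α-CO2H) | CC1(OCCO1)CC[C@@H]1[C@@]2(C)CCC[C@@](C)(C(=O)O)[C@@H]2C(=O)[C@H]3O[C@@]13C | intermediate
19 | 8α-hydroxy-6-keto acid (not isolated) | CC1(OCCO1)CC[C@@H]1[C@@]2(C)CCC[C@@](C)(C(=O)O)[C@@H]2C(=O)C[C@@]1(C)O | intermediate
20 | 6α,8α-dihydroxy acid (8β-CH3) | CC1(OCCO1)CC[C@@H]1[C@@]2(C)CCC[C@@](C)(C(=O)O)[C@@H]2[C@@H](O)C[C@@]1(C)O | intermediate
21 | methyl ester of 20 | CC1(OCCO1)CC[C@@H]1[C@@]2(C)CCC[C@@](C)(C(=O)OC)[C@@H]2[C@@H](O)C[C@@]1(C)O | intermediate
22 | 6α,8α-bis(TBS) ether of 21 | CC1(OCCO1)CC[C@@H]1[C@@]2(C)CCC[C@@](C)(C(=O)OC)[C@@H]2[C@@H](O[Si](C)(C)C(C)(C)C)C[C@@]1(C)O[Si](C)(C)C(C)(C)C | intermediate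
23 | methyl ketone (C13=O) | CC(=O)CC[C@@H]1[C@@]2(C)CCC[C@@](C)(C(=O)OC)[C@@H]2[C@@H](O[Si](C)(C)C(C)(C)C)C[C@@]1(C)O[Si](C)(C)C(C)(C)C | intermediate
24 | potassium enolate of 23, terminal (not isolated) | [K+].[O-]C(=C)CC[C@@H]1[C@@]2(C)CCC[C@@](C)(C(=O)OC)[C@@H]2[C@@H](O[Si](C)(C)C(C)(C)C)C[C@@]1(C)O[Si](C)(C)C(C)(C)C | intermediate
25 | 1-alken-2-yl triflate at C13 | C=C(OS(=O)(=O)C(F)(F)F)CC[C@@H]1[C@@]2(C)CCC[C@@](C)(C(=O)OC)[C@@H]2[C@@H](O[Si](C)(C)C(C)(C)C)C[C@@]1(C)O[Si](C)(C)C(C)(C)C | intermediate
26 | but-3-yn-1-ol | C#CCCO | starting material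
27 | (but-3-yn-1-yloxy)(tert-butyl)diphenylsilane | C#CCCO[Si](c1ccccc1)(c1ccccc1)C(C)(C)C | intermediate
28 | oxirane | C1CO1 | starting material
29 | (E)-dimethyl[4-(tert-butyldiphenylsilyloxy)-2-methylbut-1-enyl]alane (not isolated) | C[Al](C)/C=C(\C)CCO[Si](c1ccccc1)(c1ccccc1)C(C)(C)C | intermediate
30 | (E)-6-(tert-butyldiphenylsilyloxy)-4-methylhex-3-en-1-ol | OCC/C=C(\C)CCO[Si](c1ccccc1)(c1ccccc1)C(C)(C)C | intermediate
31 | (E)-6-(tert-butyldiphenylsilyloxy)-4-methylhex-3-enal | O=CC/C=C(\C)CCO[Si](c1ccccc1)(c1ccccc1)C(C)(C)C | intermediate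
32 | (14S)-allylic alcohol with C13 methylene, (E)-C16=C17, 19-OTBDPS, 6α,8α-bis(OTBS) | C=C(CC[C@@H]1[C@@]2(C)CCC[C@@](C)(C(=O)OC)[C@@H]2[C@@H](O[Si](C)(C)C(C)(C)C)C[C@@]1(C)O[Si](C)(C)C(C)(C)C)[C@@H](O)C/C=C(\C)CCO[Si](c1ccccc1)(c1ccccc1)C(C)(C)C | intermediate
33 | (14S,16S,17S)-16,17-epoxy-14-ol | C=C(CC[C@@H]1[C@@]2(C)CCC[C@@](C)(C(=O)OC)[C@@H]2[C@@H](O[Si](C)(C)C(C)(C)C)C[C@@]1(C)O[Si](C)(C)C(C)(C)C)[C@@H](O)C[C@@H]1O[C@@]1(C)CCO[Si](c1ccccc1)(c1ccccc1)C(C)(C)C | intermediate
34 | (14S)-mesylate of 33 | C=C(CC[C@@H]1[C@@]2(C)CCC[C@@](C)(C(=O)OC)[C@@H]2[C@@H](O[Si](C)(C)C(C)(C)C)C[C@@]1(C)O[Si](C)(C)C(C)(C)C)[C@@H](OS(C)(=O)=O)C[C@@H]1O[C@@]1(C)CCO[Si](c1ccccc1)(c1ccccc1)C(C)(C)C | intermediate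
35 | (14S)-mesylate (16S)-alcohol (17R)-hydroperoxide | C=C(CC[C@@H]1[C@@]2(C)CCC[C@@](C)(C(=O)OC)[C@@H]2[C@@H](O[Si](C)(C)C(C)(C)C)C[C@@]1(C)O[Si](C)(C)C(C)(C)C)[C@@H](OS(C)(=O)=O)C[C@H](O)[C@](C)(OO)CCO[Si](c1ccccc1)(c1ccccc1)C(C)(C)C | intermediate
36 | (14R,16S,17R)-1,2-dioxane with 16-OH, 17-CH3, 17-CH2CH2OTBDPS, silyl-protected decalin | C=C(CC[C@@H]1[C@@]2(C)CCC[C@@](C)(C(=O)OC)[C@@H]2[C@@H](O[Si](C)(C)C(C)(C)C)C[C@@]1(C)O[Si](C)(C)C(C)(C)C)[C@H]1C[C@H](O)[C@@](C)(CCO[Si](c2ccccc2)(c2ccccc2)C(C)(C)C)OO1 | intermediate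
37 | tetraol (6α-OH, 8α-OH, 16-OH, 19-OH) | C=C(CC[C@@H]1[C@@]2(C)CCC[C@@](C)(C(=O)OC)[C@@H]2[C@@H](O)C[C@@]1(C)O)[C@H]1C[C@H](O)[C@@](C)(CCO)OO1 | intermediate
38 | C19 aldehyde of 37 (not isolated) | C=C(CC[C@@H]1[C@@]2(C)CCC[C@@](C)(C(=O)OC)[C@@H]2[C@@H](O)C[C@@]1(C)O)[C@H]1C[C@H](O)[C@@](C)(CC=O)OO1 | intermediate
39 | trans-fused lactol, anomeric mixture (not isolated) | C=C(CC[C@@H]1[C@@]2(C)CCC[C@@](C)(C(=O)OC)[C@@H]2[C@@H](O)C[C@@]1(C)O)[C@H]1C[C@@H]2OC(O)C[C@@]2(C)OO1 | intermediate
40 | CNP0162504.1 | C=C(CC[C@@H]1[C@@]2(C)CCC[C@@](C)(C(=O)OC)[C@@H]2[C@@H](O)C[C@@]1(C)O)[C@H]1C[C@@H]2OC(=O)C[C@@]2(C)OO1 | target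

**Step count**

Total: 28 steps. Longest linear sequence: 25 steps (steps 1–18 and 22–28); steps 19–21 make the aldehyde 31.

**Steps most likely to fail**

1. Step 9. The C8 radical may return a hydrogen from C9 as well as from C7 (poor positional selectivity), or the isomerisation may run on to the tetrasubstituted C8=C9 alkene. The fallback sets out from 13 and fixes the alkene position by a reductive allylic transposition. SeO2/t-BuOOH would hydroxylate C7 from the α face to give the 7α-allylic alcohol F1. Mitsunobu reaction of F1 with o-nitrobenzenesulfonylhydrazide (PPh3, diethyl azodicarboxylate, THF, −30 °C) would give, with inversion, the 7β-sulfonylhydrazine F2. On warming this should lose the sulfinic acid to the allylic diazene F3, which expels N2 in a retro-ene step that delivers hydrogen to the methylene carbon and leaves the C7=C8 alkene. The fallback comes back to the route at 14.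

2. Step 22. The facial selectivity at the aldehyde carbon (C14) may be low, and the aldehyde may be lost by migration of its β,γ-alkene into conjugation. The fallback sets out from 25 and 31 and moves the stereocontrol from the C–C bond formation to a ketone reduction. The same coupling run without the chiral ligand, with slow addition of freshly made 31, would give the C14-epimeric allylic alcohols F4. Dess–Martin oxidation would give the enone F5, and Corey–Bakshi–Shibata reduction at −40 °C (oxazaborolidine antipode chosen for 14S, BH3·SMe2, toluene) would return the (14S)-alcohol. The fallback comes back to the route at 32.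

3. Step 26. The allylic mesylate may eliminate to the diene, or may already be lost by solvolysis under the acid of step 25, before the peroxide anion can displace it. The fallback sets out from 34 and reverses the roles of the two C–O bond formations. Displacement of the mesylate with 2-methoxyprop-2-yl hydroperoxide and CsOH (DMF, 0 °C) would give, with inversion, the (14R)-peroxyketal F6 while the epoxide is still intact. Aqueous AcOH/THF would release the (14R)-hydroperoxy epoxide F7. Acid catalysis (camphorsulfonic acid, CH2Cl2) would then let the hydroperoxide open the epoxide at the tertiary C17 with inversion (6-endo). The fallback comes back to the route at 36.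

Further compounds
F1 | step 9 | 7α-hydroxy derivative of 13 (C8 exocyclic methylene kept) | CC1(OCCO1)CC[C@@H]1[C@@]2(C)CCC[C@@](C)(CO[Si](c3ccccc3)(c3ccccc3)C(C)(C)C)[C@@H]2C[C@@H](O)C1=C
F2 | step 9 | 7β-[N-(2-nitrobenzenesulfonyl)hydrazinyl] derivative of 13 | CC1(OCCO1)CC[C@@H]1[C@@]2(C)CCC[C@@](C)(CO[Si](c3ccccc3)(c3ccccc3)C(C)(C)C)[C@@H]2C[C@H](N(N)S(=O)(=O)c3ccccc3[N+](=O)[O-])C1=C
F3 | step 9 | 7β-diazenyl derivative of 13 (allylic diazene) | CC1(OCCO1)CC[C@@H]1[C@@]2(C)CCC[C@@](C)(CO[Si](c3ccccc3)(c3ccccc3)C(C)(C)C)[C@@H]2C[C@H](N=N)C1=C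
F4 | step 22 | C14-epimeric mixture of allylic alcohol 32 | C=C(CC[C@@H]1[C@@]2(C)CCC[C@@](C)(C(=O)OC)[C@@H]2[C@@H](O[Si](C)(C)C(C)(C)C)C[C@@]1(C)O[Si](C)(C)C(C)(C)C)C(O)C/C=C(\C)CCO[Si](c1ccccc1)(c1ccccc1)C(C)(C)C
F5 | step 22 | C14 ketone (α-methylene ketone) of 32 | C=C(CC[C@@H]1[C@@]2(C)CCC[C@@](C)(C(=O)OC)[C@@H]2[C@@H](O[Si](C)(C)C(C)(C)C)C[C@@]1(C)O[Si](C)(C)C(C)(C)C)C(=O)C/C=C(\C)CCO[Si](c1ccccc1)(c1ccccc1)C(C)(C)C
F6 | step 26 | (14R)-(2-methoxyprop-2-yl)peroxy (16S,17S)-epoxide | C=C(CC[C@@H]1[C@@]2(C)CCC[C@@](C)(C(=O)OC)[C@@H]2[C@@H](O[Si](C)(C)C(C)(C)C)C[C@@]1(C)O[Si](C)(C)C(C)(C)C)[C@H](OOC(C)(C)OC)C[C@@H]1O[C@@]1(C)CCO[Si](c1ccccc1)(c1ccccc1)C(C)(C)C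
F7 | step 26 | (14R)-hydroperoxy (16S,17S)-epoxide | C=C(CC[C@@H]1[C@@]2(C)CCC[C@@](C)(C(=O)OC)[C@@H]2[C@@H](O[Si](C)(C)C(C)(C)C)C[C@@]1(C)O[Si](C)(C)C(C)(C)C)[C@H](OO)C[C@@H]1O[C@@]1(C)CCO[Si](c1ccccc1)(c1ccccc1)C(C)(C)C
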